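**Retrosynthetic overview**
1. Target ⇒ cut the C2–C3 bond of the acyl chain: docos-1-ene plus a •CH2CO2CH2CH2Ph equivalent, the mono-(2-phenylethyl) malonate (new decarboxylative anti-Markovnikov hydroalkylation, CO2 as only by-product).
2. Mono-(2-phenylethyl) malonate ⇒ Meldrum's acid + 2-phenylethanol (ester C–O bond, acetone lost).
3. Docos-1-ene ⇒ cut C11–C12: undecyl Grignard reagent + 11-bromoundec-1-ene, Cu-catalysed sp3–sp3 coupling.
4. No ring is formed (the benzene ring arrives with 2-phenylethanol); the C24 chain is assembled as C11 + C11 + C2.

Assumption: the target has no stereocentre and no stereogenic double bond, so "single enantiomer" is taken to mean this one achiral compound.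

**Step 1**
Reactants: 1 undecyl bromide (1-bromoundecane); 2 11-bromoundec-1-ene
Product: 4 docos-1-ene, via undecylmagnesium bromide 3 (not isolated)
Conditions: 1 (1.2 equiv), Mg, I2 (cat.), THF, 50 °C; then add to 2, Li2CuCl4 (3 mol%), NMP, THF, −10 °C to rt
Reagents that add atoms: none
Why: Kochi-type copper-catalysed sp3–sp3 cross-coupling of a primary alkyl Grignard reagent with a primary alkyl bromide; the terminal alkene is inert under these conditions and no stereocentre is formed.

**Step 2**
Reactants: 5 Meldrum's acid (2,2-dimethyl-1,3-dioxane-4,6-dione); 6 2-phenylethanol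
Product: 7 3-oxo-3-(2-phenylethoxy)propanoic acid
Conditions: toluene, 105 °C, 4 h; NaHCO3 extraction, then acidify
Reagents that add atoms: none
Why: Alcoholysis of Meldrum's acid, in which the alcohol opens the activated cyclic acylal at one carbonyl and acetone is expelled, stops cleanly at the mono-ester mono-acid; no stereocentre is formed.

**Step 3**
Reactants: 4 docos-1-ene; 7 3-oxo-3-(2-phenylethoxy)propanoic acid
Product: 8 2-phenylethyl tetracosanoate
Conditions: 7 (2.0 equiv), 3,6-di-tert-butyl-9-mesityl-10-phenylacridinium BF4 (3 mol%), 2,4,6-triisopropylbenzenethiol (10 mol%), 2,6-lutidine (20 mol%), DCE/TFE 4:1, 450 nm LEDs, 35 °C, Ar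
Reagents that add atoms: none
Why: Proposed new method: photoredox decarboxylative anti-Markovnikov hydro(alkoxycarbonylmethyl)ation of an unactivated 1-alkene with a malonic half-ester as a traceless acetate-radical donor — the excited acridinium (E*red about +2.0 V vs SCE) oxidises the carboxylate of 7 but not the 1-alkene or the alkylbenzene ring, the acyloxy radical loses CO2, the electrophilic ester-stabilised primary radical adds to the terminal CH2 of electron-rich 4 (polarity matched, whereas its quench by ArS–H is polarity mismatched and slow), the resulting nucleophilic secondary alkyl radical takes H from ArSH, and ArS• is reduced by the acridine radical and reprotonated by 7, so the cycle is redox-neutral; the closest known reaction types are the acridinium/thiol hydrodecarboxylation of malonic acid derivatives and the decarboxylative Giese addition, which is limited to electron-poor alkenes; no stereocentre is formed.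

**Compound list**
1 | undecyl bromide (1-bromoundecane) | CCCCCCCCCCCBr | starting material
2 | 11-bromoundec-1-ene | C=CCCCCCCCCCBr | starting material
3 | undecylmagnesium bromide | CCCCCCCCCCC[Mg]Br | intermediate
4 | docos-1-ene | CCCCCCCCCCCCCCCCCCCCC=C | intermediate
5 | Meldrum's acid (2,2-dimethyl-1,3-dioxane-4,6-dione) | CC1(C)OC(=O)CC(=O)O1 | starting material
6 | 2-phenylethanol | OCCc1ccccc1 | starting material
7 | 3-oxo-3-(2-phenylethoxy)propanoic acid | OC(=O)CC(=O)OCCc1ccccc1 | intermediate
8 | 2-phenylethyl tetracosanoate | CCCCCCCCCCCCCCCCCCCCCCCC(=O)OCCc1ccccc1 | target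

**Total step count:** 3
**Longest linear sequence:** 2 steps (step 1 then step 3; step 2 is the other branch into step 3)

**Three steps most likely to fail**

Step 3 (the proposed new step). The main risks are H-transfer from the thiol to the α-ester radical before it adds to 4 (giving 2-phenylethyl acetate), thiol–ene loss of the co-catalyst, and slow oxidation of the electron-poor carboxylate. The fallback uses known chemistry, sets out from 4 (with 6 as the ester source) and comes back at 8. Compound 6 is esterified with bromoacetic acid (TsOH cat., toluene, Dean–Stark) to give 2-phenylethyl 2-bromoacetate F1. Compound 4 is hydroborated with 9-BBN-H in THF (rt to 60 °C) to give 9-docosyl-9-borabicyclo[3.3.1]nonane F2. In the same flask F2 is treated with F1 and potassium 2,6-di-tert-butylphenoxide at 0 °C. This is the classical α-alkylation of an α-bromo ester by a B-alkyl-9-BBN (ate complex, 1,2-shift of the primary alkyl group with loss of bromide, protonation of the boron enolate), and it gives 8 directly.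

Step 1. The main risks are Wurtz homocoupling to docosane, which co-elutes with 4 (AgNO3–silica would be needed), and incomplete Grignard formation. The fallback sets out from 2 and comes back at 4. Compound 2 is heated with sodium benzenesulfinate in DMF at 80 °C to give (undec-10-en-1-ylsulfonyl)benzene F3. F3 is deprotonated with n-BuLi in THF at −78 °C and alkylated with 1 (DMPU, −78 °C to rt) to give [(docos-1-en-11-yl)sulfonyl]benzene F4, a polar compound that is easily freed from hydrocarbons. Reductive desulfonylation of F4 with 6% Na(Hg), Na2HPO4, MeOH/THF, −20 °C to rt gives 4.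

Step 2. The main risks are thermal decarboxylation of 7 to 2-phenylethyl acetate on overheating and some bis-ester formation. The fallback sets out from 6 and comes back at 7. Compound 6 is coupled with 3-tert-butoxy-3-oxopropanoic acid (DCC, DMAP cat., CH2Cl2, 0 °C to rt) to give tert-butyl 2-phenylethyl propanedioate F5. The tert-butyl ester is then cleaved with TFA/CH2Cl2 (1:4, rt) to give 7.

**Further compounds**
F1 | step 3 | 2-phenylethyl 2-bromoacetate | BrCC(=O)OCCc1ccccc1
F2 | step 3 | 9-docosyl-9-borabicyclo[3.3.1]nonane | CCCCCCCCCCCCCCCCCCCCCCB1C2CCCC1CCC2
F3 | step 1 | (undec-10-en-1-ylsulfonyl)benzene | C=CCCCCCCCCCS(=O)(=O)c1ccccc1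
F4 | step 1 | [(docos-1-en-11-yl)sulfonyl]benzene | C=CCCCCCCCCC(CCCCCCCCCCC)S(=O)(=O)c1ccccc1
F5 | step 2 | tert-butyl 2-phenylethyl propanedioate | CC(C)(C)OC(=O)CC(=O)OCCc1ccccc1
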